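The route rests on cutting the cycloheptanone ring at C7–C8 and C5–C1 (C1 tertiary carbinol, C5 CH–O-isovalerate, C6 lactone CH–O, C7 ring-fusion CH, C8 CH2, C9 ketone, C10 CH–CH3). A (4+3) cycloaddition of a chiral 1-alkoxy-2-siloxyallyl cation (C5–C6–C7) with a 2,3-disubstituted furan (C8–C9–C10–C1) should form both bonds at once and set the quaternary C1 and C5. It exploits the 1,4-relationship of the C1 hydroxyl and C8 across the seven-membered ring: the furan oxygen bridges them and later becomes the C1–OH, while the oxyallyl oxygen becomes the lactone oxygen at C6. The precursors are furan 3 and mixed-acetal silyl enol ether 7.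

Key step: step 5

Numbering used throughout: C2 = carbinol/carbonyl carbon of the butenoyl chain on C1, C11 = lactone α-carbon, C12 = lactone carbonyl, C13 = exocyclic methylene, C14 = methyl on C10. In this numbering the target is (1S,5S,6R,7S,10R).

Assumption (remark on the chemistry): the sense of induction of the 1-phenylethyl auxiliary is taken to call for (R)-1-phenylethanol; if the sense proved opposite, (S)-1-phenylethanol would be used with no other change.

Step 1
Reactants: 1 methyl 3-methylfuran-2-carboxylate
Product: 2 (3-methylfuran-2-yl)methanol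
Conditions: LiAlH4, Et2O, 0 °C
Reagents that add atoms: none
Why: Ester reduction with LiAlH4 should give the furfuryl alcohol; the furan ring is inert to hydride and no stereocentre is formed.

Step 2
Reactants: 2 (3-methylfuran-2-yl)methanol
Product: 3 2-[(benzyloxy)methyl]-3-methylfuran
Conditions: NaH, BnBr, n-Bu4NI (cat.), THF, 0 °C → rt
Reagents that add atoms: benzyl bromide, BrCc1ccccc1
Why: Williamson etherification of the alkoxide; the benzyl ether should survive the silyl triflate, amide bases, borane and SmI2 to come and leaves together with the auxiliary in step 11.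

Step 3
Reactants: 4 1,1-dimethoxypropan-2-one (excess); 5 (R)-1-phenylethanol
Product: 6 1-methoxy-1-[(R)-1-phenylethoxy]propan-2-one (both acetal epimers)
Conditions: PPTS (cat.), cyclohexane, reflux, removal of MeOH
Reagents that add atoms: none
Why: Acid-catalysed transacetalisation driven by removal of methanol; the carbinol C–O bond of 5 is not broken, so its configuration is kept, and the new acetal centre is erased on ionisation in step 5.

Step 4
Reactants: 6 mixed acetal ketone
Product: 7 triethyl({3-methoxy-3-[(R)-1-phenylethoxy]prop-1-en-2-yl}oxy)silane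
Conditions: LiN(iPr)2, THF, −78 °C; Et3SiCl, −78 °C → rt
Reagents that add atoms: chlorotriethylsilane, CC[Si](Cl)(CC)CC
Why: Kinetic deprotonation at the unhindered methyl group (not at the doubly oxygenated acetal C–H) and O-silylation should give the silyl enol ether.

Step 5
Reactants: 3 2-[(benzyloxy)methyl]-3-methylfuran; 7 silyl enol ether (1.5 equiv)
Product: 9 (4+3) adduct 1-[(benzyloxy)methyl]-7-methyl-2-[(R)-1-phenylethoxy]-8-oxabicyclo[3.2.1]oct-6-en-3-one (alkoxy group equatorial and anti to the oxygen bridge), via Z-configured siloxyallyl cation triflate 8 (not isolated)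
Conditions: TMSOTf (0.2 equiv), CH2Cl2, −95 °C
Reagents that add atoms: none
Why: Catalytic TMSOTf ionises acetal 7 with loss of the methoxy group to the Z-configured 1-alkoxy-2-siloxyallyl cation 8, which adds across the 2,5-positions of furan 3 in a (4+3) cycloaddition (4π diene plus 2π allyl cation, suprafacial on both partners, concerted-asynchronous or stepwise), forming C7–C8 and C5–C1 and, after loss of the triethylsilyl group, the C6 ketone. The closest known reaction type is the low-temperature (4+3) cycloaddition of 1-phenylethyl mixed-acetal silyl enol ethers with furan, which gives enantiopure 2-alkoxy-8-oxabicyclo[3.2.1]oct-6-en-3-ones. The seven-membered carbocycle is closed by this intermolecular cycloaddition, and the bridged tetrahydropyranone ring (O, C1, C5, C6, C7, C8) closes in the same event with the furan oxygen as the one-atom bridge. C5 is controlled by the auxiliary together with the compact, endo-like transition state of the Z cation, which places the alkoxy group equatorial and anti to the oxygen bridge; C1 and C8 follow from the suprafacial addition to the furan. The step needs orientational selectivity (alkoxy-bearing C5 to the substituted furan carbon C1): the first bond is expected between the unhindered CH2 terminus C7, which is remote from the donor oxygen and carries the larger LUMO coefficient, and the unsubstituted, most accessible furan carbon C8, as in the syn-selective cycloadditions of heteroatom-stabilised oxyallyl cations with 2-substituted furans, after which C5 closes onto C1. The low temperature should suppress Friedel–Crafts-type substitution of the furan and ionisation of the furfuryl ether.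

Step 6
Reactants: 9 (4+3) adduct
Product: 10 methyl ester of the C7-acetic acid (keto ester; CH2CO2Me axial at C7 and syn to the oxygen bridge)
Conditions: LiN(iPr)2, THF, −78 °C; BrCH2CO2Me, DMPU, −78 → −30 °C
Reagents that add atoms: methyl bromoacetate, COC(=O)CBr
Why: Kinetic lithium enolate formation should occur at the CH2 group C7 and not at the alkoxy-bearing, neopentyl C5, and the enolate alkylation (SN2) takes place on the face syn to the oxygen bridge, away from the two-carbon bridge, which sets C7 with the axial arm that the target needs.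

Step 7
Reactants: 10 keto ester
Product: 12 cis-fused γ-lactone (C6–O equatorial and C7–C11 axial on the oxabicycle), via equatorial C6 hydroxy ester 11 (not isolated)
Conditions: SmI2 (2.5 equiv), THF–MeOH, −78 °C → rt; then PPTS (cat.), PhMe, 50 °C
Reagents that add atoms: none
Why: Single-electron (ketyl) reduction with SmI2 should give the thermodynamically preferred equatorial C6 alcohol, trans to the equatorial C5 ether (whose C–O bond lies near the carbonyl plane and cannot become anti-periplanar, so it is not expelled), and this alcohol, cis to the axial C7 arm, closes the cis-fused lactone by intramolecular transesterification.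

Step 8
Reactants: 12 lactone
Product: 13 C9 exo alcohol with endo C10 methyl group
Conditions: BH3·THF, THF, 0 °C; then 30% H2O2, pH 7 phosphate buffer, 0 °C → rt
Reagents that add atoms: hydrogen peroxide, OO
Why: Hydroboration–oxidation: boron adds to the less substituted C9 on the exo face (syn to the oxygen bridge) of the strained alkene faster than borane attacks the lactone, which gives the exo C9 alcohol and, by syn delivery of hydrogen, an endo C10 methyl group that is corrected in step 10.

Step 9
Reactants: 13 C9 alcohol
Product: 14 α-[(dimethylamino)methyl] lactone (either C11 epimer)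
Conditions: LiN(iPr)2 (2.3 equiv), THF, −78 °C; (CH2=NMe2)I, −78 → 0 °C
Reagents that add atoms: dimethyl(methylidene)ammonium iodide (Eschenmoser's salt), C=[N+](C)C.[I-]
Why: Mannich reaction of the lactone enolate (the C9 alkoxide forms first and is inert); the β-dimethylamino group masks the α-methylene lactone through the oxidation, hydrogenolysis, chromium and SmI2 steps, and the new C11 centre is removed in step 16.

Step 10
Reactants: 14 amino alcohol
Product: 16 C9 ketone with exo C10 methyl group, via endo-methyl C9 ketone 15 (not isolated)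
Conditions: Dess–Martin periodinane, NaHCO3, CH2Cl2, 0 °C → rt; then DBU (0.3 equiv), PhMe, rt
Reagents that add atoms: none
Why: Dess–Martin oxidation gives the ketone, and base equilibration through the C9–C10 enolate (C8 is a bridgehead and cannot enolise) should move the methyl group from the endo position, where it clashes with the axial C6–H, to the exo position, which is the C10 configuration of the target.

Step 11
Reactants: 16 exo-methyl ketone
Product: 17 diol (free C5–OH and primary C2–OH)
Conditions: H2 (1 atm), Pd(OH)2/C, EtOAc–EtOH, rt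
Reagents that add atoms: none
Why: Hydrogenolysis cleaves both benzylic C–O bonds (benzyl ether and 1-phenylethyl ether) while ketone, lactone and amine are inert; no alkene is present at this stage.

Step 12
Reactants: 17 diol
Product: 18 hydroxy aldehyde (C2 aldehyde on C1)
Conditions: Cu(MeCN)4OTf (5 mol %), 2,2'-bipyridine, TEMPO, N-methylimidazole, air, MeCN, rt
Reagents that add atoms: none
Why: Copper/nitroxyl aerobic oxidation is selective for the primary alcohol over the hindered secondary C5 alcohol and tolerates the tertiary amine; the aldehyde has no α-hydrogen.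

Step 13
Reactants: 18 hydroxy aldehyde
Product: 19 C5 isovalerate aldehyde
Conditions: 3-methylbutanoyl chloride, pyridine, DMAP (cat.), CH2Cl2, 0 °C → rt
Reagents that add atoms: 3-methylbutanoyl chloride, CC(C)CC(=O)Cl
Why: DMAP-catalysed acylation of the only free hydroxyl installs the ester of the target; the non-enolisable aldehyde and the ketone are unaffected.

Step 14
Reactants: 19 isovalerate aldehyde
Product: 20 (Z)-allylic alcohol (both C2 epimers)
Conditions: (Z)-1-bromoprop-1-ene, CrCl2 (5 equiv), NiCl2 (2 mol %), DMSO, rt
Reagents that add atoms: (Z)-1-bromoprop-1-ene, C/C=C\Br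
Why: Nozaki–Hiyama–Kishi coupling: the alkenylchromium species adds to the aldehyde only (ketone, lactone and ester are tolerated) with retention of the Z geometry of the disubstituted alkenyl halide; the carbinol configuration is irrelevant because it is oxidised in step 17.

Step 15
Reactants: 20 allylic alcohol
Product: 21 monocyclic cycloheptanone with free C1 tertiary alcohol and C8 methylene
Conditions: SmI2 (2.2 equiv), THF–MeOH, −78 °C
Reagents that add atoms: none
Why: SmI2 reduction of an α-alkoxy ketone: two single-electron transfers to the C9 ketone expel the bridging oxygen from C8, as known for oxa-bridged bicyclic ketones, which opens the bridge to the C8 methylene and the C1 hydroxyl; C2 is still a carbinol, so the C1–O bond is not at risk.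

Step 16
Reactants: 21 amino diol
Product: 23 α-methylene lactone diol, via trimethylammonium iodide 22 (not isolated)
Conditions: MeI, CH2Cl2–MeOH, rt; then aq. NaHCO3, rt
Reagents that add atoms: none
Why: N-Methylation and mild-base E1cB elimination of trimethylamine (Hofmann-type elimination of a Mannich base) should release the α-methylene lactone; it is done before the enone exists so that the amine set free cannot isomerise a Z-enone.

Step 17
Reactants: 23 α-methylene lactone diol
Product: 24 CNP0283951.2
Conditions: Dess–Martin periodinane, NaHCO3, CH2Cl2, 0 °C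
Reagents that add atoms: none
Why: Dess–Martin oxidation of the secondary allylic alcohol should give the (Z)-enone without touching the tertiary alcohol; buffered, cold conditions are chosen to preserve the Z alkene and the β-hydroxy ketone.

Compound list
1 | methyl 3-methylfuran-2-carboxylate | COC(=O)c1occc1C | starting material
2 | (3-methylfuran-2-yl)methanol | OCc1occc1C | intermediate
3 | 2-[(benzyloxy)methyl]-3-methylfuran | Cc1ccoc1COCc1ccccc1 | intermediate
4 | 1,1-dimethoxypropan-2-one | CC(=O)C(OC)OC | starting material
5 | (R)-1-phenylethanol | C[C@@H](O)c1ccccc1 | starting material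
6 | 1-methoxy-1-[(R)-1-phenylethoxy]propan-2-one, both acetal epimers | CC(=O)C(OC)O[C@H](C)c1ccccc1 | intermediate
7 | triethyl({3-methoxy-3-[(R)-1-phenylethoxy]prop-1-en-2-yl}oxy)silane, both acetal epimers | C=C(O[Si](CC)(CC)CC)C(OC)O[C@H](C)c1ccccc1 | intermediate
8 | Z-configured 1-[(R)-1-phenylethoxy]-2-(triethylsiloxy)allyl cation triflate | C=C(O[Si](CC)(CC)CC)C=[O+][C@H](C)c1ccccc1.[O-]S(=O)(=O)C(F)(F)F | intermediate (not isolated)
9 | 1-[(benzyloxy)methyl]-7-methyl-2-[(R)-1-phenylethoxy]-8-oxabicyclo[3.2.1]oct-6-en-3-one; alkoxy group at C5 equatorial, anti to the oxygen bridge and cis to the C1 substituent | O=C1C[C@H]2C=C(C)[C@@](O2)(COCc2ccccc2)[C@H]1O[C@H](C)c1ccccc1 | intermediate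
10 | keto ester: 9 with CH2CO2Me at C7, axial and syn to the oxygen bridge | O=C1[C@H](CC(=O)OC)[C@H]2C=C(C)[C@@](O2)(COCc2ccccc2)[C@H]1O[C@H](C)c1ccccc1 | intermediate
11 | hydroxy ester: C6–OH equatorial, trans to the C5 ether and cis to the C7 arm | O[C@@H]1[C@H](CC(=O)OC)[C@H]2C=C(C)[C@@](O2)(COCc2ccccc2)[C@H]1O[C@H](C)c1ccccc1 | intermediate (not isolated)
12 | tricyclic cis-fused γ-lactone (C6–O and C7–C11 on the bridge face) with C9=C10 alkene | C1C(=O)O[C@@H]2[C@H]1[C@H]3C=C(C)[C@@](O3)(COCc3ccccc3)[C@H]2O[C@H](C)c1ccccc1 | intermediate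
13 | lactone alcohol: C9–OH exo (syn to the oxygen bridge), C10 methyl endo | C1C(=O)O[C@@H]2[C@H]1[C@H]3[C@H](O)[C@@H](C)[C@@](O3)(COCc3ccccc3)[C@H]2O[C@H](C)c1ccccc1 | intermediate
14 | 13 with CH2NMe2 at C11 (C11 configuration not defined, removed later) | CN(C)CC1C(=O)O[C@@H]2[C@H]1[C@H]3[C@H](O)[C@@H](C)[C@@](O3)(COCc3ccccc3)[C@H]2O[C@H](C)c1ccccc1 | intermediate
15 | C9 ketone with endo C10 methyl | CN(C)CC1C(=O)O[C@@H]2[C@H]1[C@H]3C(=O)[C@@H](C)[C@@](O3)(COCc3ccccc3)[C@H]2O[C@H](C)c1ccccc1 | intermediate (not isolated)
16 | C9 ketone with exo C10 methyl (syn to the oxygen bridge) | CN(C)CC1C(=O)O[C@@H]2[C@H]1[C@H]3C(=O)[C@H](C)[C@@](O3)(COCc3ccccc3)[C@H]2O[C@H](C)c1ccccc1 | intermediate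
17 | diol: C5–OH and C1–CH2OH | CN(C)CC1C(=O)O[C@@H]2[C@H]1[C@H]3C(=O)[C@H](C)[C@@](O3)(CO)[C@H]2O | intermediate
18 | hydroxy aldehyde: C1–CHO, C5–OH | CN(C)CC1C(=O)O[C@@H]2[C@H]1[C@H]3C(=O)[C@H](C)[C@@](O3)(C=O)[C@H]2O | intermediate
19 | C5 3-methylbutanoate of 18 | CN(C)CC1C(=O)O[C@@H]2[C@H]1[C@H]3C(=O)[C@H](C)[C@@](O3)(C=O)[C@H]2OC(=O)CC(C)C | intermediate
20 | (Z)-1-hydroxybut-2-enyl derivative at C1 (both C2 epimers) | CN(C)CC1C(=O)O[C@@H]2[C@H]1[C@H]3C(=O)[C@H](C)[C@@](O3)(C(O)/C=C\C)[C@H]2OC(=O)CC(C)C | intermediate
21 | ring-opened cycloheptanone: C1–OH, C8 H2, C9 ketone, Mannich base (both C2 epimers) | CN(C)CC1C(=O)O[C@@H]2[C@H]1CC(=O)[C@H](C)[C@@](O)(C(O)/C=C\C)[C@H]2OC(=O)CC(C)C | intermediate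
22 | trimethylammonium iodide of 21 | C[N+](C)(C)CC1C(=O)O[C@@H]2[C@H]1CC(=O)[C@H](C)[C@@](O)(C(O)/C=C\C)[C@H]2OC(=O)CC(C)C.[I-] | intermediate (not isolated)
23 | α-methylene lactone with C2 carbinol (both C2 epimers) | C=C1C(=O)O[C@@H]2[C@H]1CC(=O)[C@H](C)[C@@](O)(C(O)/C=C\C)[C@H]2OC(=O)CC(C)C | intermediate
24 | CNP0283951.2 | C=C1C(=O)O[C@@H]2[C@H]1CC(=O)[C@H](C)[C@@](O)(C(=O)/C=C\C)[C@H]2OC(=O)CC(C)C | target

Total step count: 17 steps.
Longest linear sequence: 15 steps (steps 1, 2 and 5–17); steps 3 and 4 make the second partner of the key step.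

Steps most likely to fail

Step 5. The two partners may unite in the opposite orientation (the alkoxy-bearing terminus bonding to the unsubstituted furan carbon, which the 3-methyl group electronically favours), or the faces of the cation may be poorly discriminated. The fallback leaves the methyl group out of the diene and brings it in later; it sets out from 7. Furfuryl alcohol is benzylated (NaH, BnBr) to 2-[(benzyloxy)methyl]furan F1, whose single 2-substituent is the only directing group in the cycloaddition with 7 (TMSOTf, CH2Cl2, −95 °C), giving the des-methyl adduct F2. Alkylation as in step 6 gives the keto ester F3, and SmI2 reduction gives the hydroxy ester F4 and from it the lactone F5. Hydroboration with 9-BBN (boron at C9, remote from the quaternary bridgehead) and oxidation give the C9 alcohol F6, and Dess–Martin oxidation gives the ketone F7. LiN(SiMe3)2 and MeI at −78 °C give the exo-methyl ketone F8, since alkylation on the exo face sets C10 directly. NaBH4 masks the ketone as the alcohol F9, the Mannich reaction of step 9 gives the amino alcohol F10, and Dess–Martin oxidation returns to the route at 16.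

Step 7. The ketyl may expel the C5 alkoxy group, or protonation may deliver the axial alcohol, which cannot close the lactone. The fallback sets out from 10: LiBH(s-Bu)3 (THF, −78 °C) attacks from the face away from the two-carbon bridge and gives the axial C6 hydroxy ester F11. LiOH hydrolysis gives the hydroxy acid F12, and Mitsunobu lactonisation (PPh3, DIAD) closes the lactone with inversion at C6 and returns to the route at 12.

Step 6. Deprotonation may occur at the alkoxy-bearing C5, the hindered enolate may be O-alkylated or react sluggishly, and the axial product may epimerise. The fallback sets out from 9: condensation with 1,1-dimethylhydrazine gives the dimethylhydrazone F13. Its aza-enolate (LiN(iPr)2), formed at the less substituted α-carbon C7, is alkylated axially with methyl bromoacetate to the alkylated hydrazone F14, and hydrolysis (aq. CuCl2, pH 7) returns to the route at 10.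

Further compounds
F1 | step 5 | 2-[(benzyloxy)methyl]furan | c1coc(COCc2ccccc2)c1
F2 | step 5 | 1-[(benzyloxy)methyl]-2-[(R)-1-phenylethoxy]-8-oxabicyclo[3.2.1]oct-6-en-3-one | O=C1C[C@H]2C=C[C@@](O2)(COCc2ccccc2)[C@H]1O[C@H](C)c1ccccc1
F3 | step 5 | des-methyl keto ester (axial CH2CO2Me at C7) | O=C1[C@H](CC(=O)OC)[C@H]2C=C[C@@](O2)(COCc2ccccc2)[C@H]1O[C@H](C)c1ccccc1
F4 | step 5 | des-methyl equatorial C6 hydroxy ester (not isolated) | O[C@@H]1[C@H](CC(=O)OC)[C@H]2C=C[C@@](O2)(COCc2ccccc2)[C@H]1O[C@H](C)c1ccccc1
F5 | step 5 | des-methyl cis-fused lactone | C1C(=O)O[C@@H]2[C@H]1[C@H]3C=C[C@@](O3)(COCc3ccccc3)[C@H]2O[C@H](C)c1ccccc1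
F6 | step 5 | des-methyl C9 exo alcohol | C1C(=O)O[C@@H]2[C@H]1[C@H]3[C@H](O)C[C@@](O3)(COCc3ccccc3)[C@H]2O[C@H](C)c1ccccc1
F7 | step 5 | des-methyl C9 ketone | C1C(=O)O[C@@H]2[C@H]1[C@H]3C(=O)C[C@@](O3)(COCc3ccccc3)[C@H]2O[C@H](C)c1ccccc1
F8 | step 5 | exo-methyl C9 ketone without the Mannich group | C1C(=O)O[C@@H]2[C@H]1[C@H]3C(=O)[C@H](C)[C@@](O3)(COCc3ccccc3)[C@H]2O[C@H](C)c1ccccc1
F9 | step 5 | exo-methyl C9 alcohol (C9 configuration not defined) | C1C(=O)O[C@@H]2[C@H]1[C@H]3C(O)[C@H](C)[C@@](O3)(COCc3ccccc3)[C@H]2O[C@H](C)c1ccccc1
F10 | step 5 | exo-methyl C9 alcohol with CH2NMe2 at C11 | CN(C)CC1C(=O)O[C@@H]2[C@H]1[C@H]3C(O)[C@H](C)[C@@](O3)(COCc3ccccc3)[C@H]2O[C@H](C)c1ccccc1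
F11 | step 7 | axial C6 hydroxy ester | O[C@H]1[C@H](CC(=O)OC)[C@H]2C=C(C)[C@@](O2)(COCc2ccccc2)[C@H]1O[C@H](C)c1ccccc1
F12 | step 7 | axial C6 hydroxy acid | O[C@H]1[C@H](CC(=O)O)[C@H]2C=C(C)[C@@](O2)(COCc2ccccc2)[C@H]1O[C@H](C)c1ccccc1
F13 | step 6 | N,N-dimethylhydrazone of 9 | CN(C)N=C1C[C@H]2C=C(C)[C@@](O2)(COCc2ccccc2)[C@H]1O[C@H](C)c1ccccc1
F14 | step 6 | N,N-dimethylhydrazone of 10 | CN(C)N=C1[C@H](CC(=O)OC)[C@H]2C=C(C)[C@@](O2)(COCc2ccccc2)[C@H]1O[C@H](C)c1ccccc1
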